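The data come from a simulation from invented constants, and the scatter is random.

How much of the E ends as L, Z and G in a flask charged at 0.50 M and read at 4.0 h, and does anything still move there?

| flask | E | remark | time |
|---|---|---|---|
| winter | 0.25 M | run made earlier |  |
| dawn | 0.38 M | run made earlier |  |
| flask | 0.50 M |  | 4.0 h |

| run | time / h | E / % | L / % | Z / % | G / % |
|---|---|---|---|---|---|
| winter | 0.200 | 0 | 42.3 | 32.4 | 18.6 |
| winter | 0.417 | 0 | 42.4 | 34.2 | 18.4 |
| winter | 1.00 | 0.7 | 41.7 | 33.1 | 18.1 |
| winter | 2.50 | 0 | 41.8 | 32.6 | 19.3 |
| dawn | 0.200 | 1.1 | 32.9 | 33.7 | 26.4 |
| dawn | 0.417 | 0.6 | 33.3 | 34.4 | 26.2 |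
| dawn | 1.00 | 0 | 33.2 | 34.4 | 27.5 |
| dawn | 2.50 | 0.2 | 32.5 | 33.6 | 26.3 |

(each reading ± 0.5 percentage points)

- at 4.0 h, what has stopped the reaction, if anything has (forward and back rates have come level / it is still moving / all of E has reacted)
- how much of the E has reacted by 4.0 h
- how much L there is at 4.0 h, in percent of the E charged
- how much Z there is at 4.0 h, in percent of the E charged
- how much G there is at 4.0 h, in percent of the E charged

- in percentages every species weighs as the E in it: one Z counts as two
- in percentages every species weighs as the E in it: one G counts as three
- the reaction counts as stopped when no species that holds the E changes by six tenths of a point or more over the second half of the time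

In the winter and dawn runs, E reads at most 1.1% from 0.200 h on, and the products stand within a few multiples of the scatter up to 2.50 h, a time shorter than the flask's. The reckoning here therefore expects the flask to read no E at its time, with a split set early, which is kinetic control. The charge moves that split, but two things stay nearly constant. Z averages 33.1% in winter and 34.0% at dawn. The sum of L, Z and G averages 93.7% and 93.6%. Freezing both leaves L trading against G.

L averages 42.0% in winter and falls to 33.0% at dawn. If that fall continues, the dawn value bounds the flask's L from above. If the fall does not steepen, a straight line in cE gives the bound from below, 24.6%. To tighten the bracket, take the loss as equal for each doubling of cE: the two runs then give 15 percentage points, the doubling toll. The flask holds twice the winter charge, so L comes to 27.0%. With Z frozen at 33.6%, G comes to 33.1%.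

The forecast, judging “the product split is fixed early”, says all of E has reacted, with 100% of the E reacted, L 27.3%, Z 33.2% and G 33.2%. Its L lies inside the bracket, close to this reckoning but not equal to it.

In the flask all of E has reacted: 100% of the E has reacted, with L 27.4%, Z 34.2% and G 32.6%. At 40.0 h L still stands at 27.4%. The one doubling from winter cost 15 points, against a toll of 15 points.

    E → L (k = 0.00580 s⁻¹)
    2 E → J (k = 0.00752 M⁻¹ s⁻¹)
    E + J → G (k = 0.0674 M⁻¹ s⁻¹)
    E + L → Z (k = 0.0277 M⁻¹ s⁻¹)

For the neighbour charged with 0.30 M, the toll gives L 38.1%. The computed neighbour holds 38.0%.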